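**Assumptions:** The target has no stereocenters, so "single enantiomer" is moot. The only stereo element in the route is the E-enone of chalcone 8, which is lost on cyclisation. I assume 2,6-dihydroxy-4-methoxyacetophenone (1) is purchasable. If not, it comes from phloroacetophenone by selective 4-O-methylation.

## Retrosynthesis
- Target ← global MOM removal from a bis-MOM flavone, which is the C5-OH and C4'-OH masking.
- Flavone (pyranone ring C) ← oxidative cyclodehydrogenation of a 2'-hydroxychalcone (I2/DMSO).
- Chalcone ← Claisen–Schmidt condensation of a 3-prenyl-6-MOMO-2-hydroxy-4-methoxyacetophenone with 2-methoxy-4-MOMO-benzaldehyde.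
- The prenyl group is installed first on the symmetric acetophenone 1, so C3 and C5 are equivalent and C8 regiochemistry is fixed. Masking the less hindered 6-OH leaves only the OH beside the prenyl group free to close the ring. That places the prenyl group at C8 and the OH at C5.

## Route

**Step 1**
Reactants: 1 (2',6'-dihydroxy-4'-methoxyacetophenone); 2 (prenyl bromide, 1-bromo-3-methylbut-2-ene)
Product: 3 (1-[2,6-dihydroxy-4-methoxy-3-(3-methylbut-2-enyl)phenyl]ethanone)
Conditions: KOH (2.2 equiv), H2O, 0 °C → rt, 16 h
Reagents that add atoms: prenyl bromide, CC(C)=CCBr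
Why: Phenoxide C-alkylation (ortho-selective SN2) of the phloroglucinol-type ring. Ring symmetry means mono-C3 prenylation gives one regioisomer; use about 1 equiv of 2 to limit bis-prenylation. No stereocenter is formed.

**Step 2**
Reactants: 3; 4 (chloromethyl methyl ether, MOMCl)
Product: 5 (1-[2-hydroxy-6-(methoxymethoxy)-4-methoxy-3-prenylphenyl]ethanone)
Conditions: MOMCl (1.0 equiv), DIPEA, CH2Cl2, 0 °C → rt
Reagents that add atoms: MOMCl, COCCl
Why: Phenol O-alkylation (MOM protection). The 2-OH is flanked by acetyl and prenyl, so the less hindered 6-OH reacts preferentially. This leaves a single free OH for later ring closure.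

**Step 3**
Reactants: 6 (4-hydroxy-2-methoxybenzaldehyde); 4 (MOMCl)
Product: 7 (2-methoxy-4-(methoxymethoxy)benzaldehyde)
Conditions: MOMCl, DIPEA, CH2Cl2, 0 °C → rt
Reagents that add atoms: MOMCl, COCCl
Why: MOM protection of the phenol so that it survives the strongly basic Claisen–Schmidt step.

**Step 4**
Reactants: 5; 7
Product: 8 ((E)-chalcone: 1-[2-hydroxy-4-methoxy-6-(MOMO)-3-prenylphenyl]-3-[2-methoxy-4-(MOMO)phenyl]prop-2-en-1-one)
Conditions: KOH (50% aq), EtOH, rt, 48 h
Reagents that add atoms: none
Why: Claisen–Schmidt aldol condensation. Dehydration gives the thermodynamic E-enone, and MOM ethers are base-stable. Any flavanone that forms by oxa-Michael addition is funnelled to the flavone in Step 5.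

**Step 5**
Reactants: 8
Product: 9 (5,4'-bis-MOM ether of the target flavone: 2-[2-methoxy-4-(MOMO)phenyl]-5-(MOMO)-7-methoxy-8-prenylchromen-4-one)
Conditions: I2 (0.2 equiv), DMSO, 130 °C, 1–2 h; Na2S2O3 workup
Reagents that add atoms: none
Why: Iodine-catalysed oxidative cyclodehydrogenation (oxa-Michael addition, α-iodination, HI elimination, with DMSO reoxidising iodide). The only free phenol is the one next to the prenyl group, so the ring closes to give the 8-prenyl, 5-OMOM pattern. The C2=C3 double bond is formed and no stereocenter results.

**Step 6**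
Reactants: 9
Product: 10 (target)
Conditions: 2 M HCl, MeOH/THF (1:1), 50 °C, 3 h
Reagents that add atoms: none
Why: Acid-catalysed hydrolysis of both MOM acetals, including the labile peri-5-OMOM, frees the 5-OH and 4'-OH. The aryl methyl ethers, the flavone and the prenyl group are retained under these mild conditions.

## Checks
- **Structure match:** Ring C is a 4H-chromen-4-one. The A ring carries 5-OH, 7-OMe and 8-prenyl. The B ring is attached at C2 and carries 2'-OMe and 4'-OH. This matches the target SMILES.
- **Atom balance:** Each step conserves atoms. Step 1 loses HBr, Steps 2 and 3 lose HCl, Step 4 loses H2O, Step 5 loses H2 (taken up by DMSO), and Step 6 loses 2 CH2O (with MeOH).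
- **Functional-group survival:** The MOM ethers survive KOH and I2/DMSO. The prenyl group is carried through, with the risks flagged below.
- **Stereochemistry:** There are no stereocenters to set or scramble.

## Compound list
| No. | Name | SMILES | Role |
|---|---|---|---|
| 1 | 2',6'-Dihydroxy-4'-methoxyacetophenone | CC(=O)c1c(O)cc(OC)cc1O | starting material |
| 2 | Prenyl bromide | CC(C)=CCBr | starting material |
| 3 | 1-(2,6-Dihydroxy-4-methoxy-3-prenylphenyl)ethanone | CC(=O)c1c(O)c(CC=C(C)C)c(OC)cc1O | intermediate |
| 4 | Chloromethyl methyl ether (MOMCl) | COCCl | starting material |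
| 5 | 1-(2-Hydroxy-6-MOMO-4-methoxy-3-prenylphenyl)ethanone | CC(=O)c1c(O)c(CC=C(C)C)c(OC)cc1OCOC | intermediate |
| 6 | 4-Hydroxy-2-methoxybenzaldehyde | COc1cc(O)ccc1C=O | starting material |
| 7 | 2-Methoxy-4-(MOMO)benzaldehyde | COCOc1ccc(C=O)c(OC)c1 | intermediate |
| 8 | (E)-Chalcone (2'-OH, 6'-OMOM, 4'-OMe, 3'-prenyl; B ring 2-OMe, 4-OMOM) | COCOc1ccc(/C=C/C(=O)c2c(O)c(CC=C(C)C)c(OC)cc2OCOC)c(OC)c1 | intermediate |
| 9 | 5,4'-Bis-MOM flavone | COCOc1ccc(-c2cc(=O)c3c(OCOC)cc(OC)c(CC=C(C)C)c3o2)c(OC)c1 | intermediate |
| 10 | Target | COc1cc(O)ccc1-c1cc(=O)c2c(O)cc(OC)c(CC=C(C)C)c2o1 | target |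

## Totals
Total steps: 6. Longest linear sequence: 5 (1 → 3 → 5 → 8 → 9 → 10), with the aldehyde branch 6 → 7 joining at Step 4.

## Three steps most likely to fail
1. **Step 1 (C-prenylation):** O-prenylation and bis-prenylation lower the yield.
   - Fallback: iodinate 1 at C3 (NIS; the ring is symmetric, so there is one product), then couple to a prenyl-boron or prenyl-zinc reagent with Pd catalysis. Check for α/γ (reverse-prenyl) selectivity.
2. **Step 2 (mono-MOM regioselectivity):** Bis-protection or protection at the hindered OH would derail the ring closure.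
   - Fallback: start from 2-hydroxy-4,6-dimethoxyacetophenone. Prenylate, build the 5,7,2'-trimethoxy flavone, then remove the 5-OMe selectively with BCl3 (chelation control) together with the MOM group.
3. **Step 5 (I2/DMSO cyclisation):** Iodine may cyclise the ortho-prenyl phenol or cleave a MOM group.
   - Fallback: oxidant-free Baker–Venkataraman route. Esterify the free OH of 5 with 2-methoxy-4-MOMO-benzoyl chloride (from Pinnick oxidation of 7), rearrange with LiHMDS to the 1,3-diketone, then cyclodehydrate with PPTS.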